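**Retrosynthetic overview**

1. Target 22 ⇐ 6α-ol 18 (butanoylation; acetonide → C14 aldehyde → vinyl) ⇐ ring-B 5,7-diene 16, whose α-face hydroboration sets C5 and C6 together under control of the C10 methyl and the C9 chain.
2. 16 ⇐ Δ5-octalin 12 (allylic oxidation at C7, methylation at C8, enol triflate reduction) ⇐ tertiary alcohol 11 ⇐ hydrogenation of the RCM product 10.
3. Enabling feature: the C2–C3 bond of ring A is an unfunctionalised CH2–CH2 link between C1 (on quaternary C10) and quaternary C4. An allyl group on C10 and a 1,1-dimethylallyl group on C5 of ring B are therefore ideal ring-closing metathesis partners, and the new C2=C3 alkene is simply hydrogenated.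
4. Diene 9 ⇐ ketone 8 + prenyl Grignard (γ-attack on the C5 carbonyl); 8 ⇐ 2-methylcyclohex-2-enone 5 + side-chain Grignard 6 + allyl iodide. A Cu-catalysed asymmetric conjugate addition sets C9, and allylation of the enolate relays it to quaternary C10.
5. Ring order: ring B is bought as the cyclohexenone, ring A is closed by RCM; C13 is bought with (R)-citramalic acid.

Key step: step 6

Remark: labdane numbering is used in the names (C1–C10 decalin, C11–C16 side chain, C17 on C8, C18/C19 on C4, C20 on C10; α = face opposite C20); R* = 2-[(4R)-2,2,4-trimethyl-1,3-dioxolan-4-yl]ethyl; the C5 configuration of 9–11 and the C8 configuration of 14 are drawn for the expected major epimer and are inconsequential, because both centres become sp2 later.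

**Route**

Step 1
Reactants: 1 (R)-citramalic acid
Product: 2 (2R)-2-methylbutane-1,2,4-triol
Conditions: BH3·SMe2, B(OMe)3, THF, 0 °C → rt; then MeOH
Reagents that add atoms: none
Why: Borane reduction of both carboxyl groups to CH2OH leaves the tertiary carbinol centre (the future C13) untouched, so its (R) configuration is bought from the chiral pool.

Step 2
Reactants: 2 (2R)-2-methylbutane-1,2,4-triol
Product: 3 2-[(4R)-2,2,4-trimethyl-1,3-dioxolan-4-yl]ethan-1-ol
Conditions: 2,2-dimethoxypropane, TsOH·H2O (cat.), acetone, rt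
Reagents that add atoms: 2,2-dimethoxypropane (COC(C)(C)OC)
Why: Acid-catalysed acetonide formation under thermodynamic control should favour the five-membered dioxolane across the 1,2-diol, masking the future C13–OH and C14 together and leaving the C11 hydroxyl free.

Step 3
Reactants: 3 2-[(4R)-2,2,4-trimethyl-1,3-dioxolan-4-yl]ethan-1-ol
Product: 4 (4R)-4-(2-bromoethyl)-2,2,4-trimethyl-1,3-dioxolane
Conditions: CBr4, PPh3, imidazole, CH2Cl2, 0 °C
Reagents that add atoms: carbon tetrabromide (BrC(Br)(Br)Br)
Why: Appel bromination replaces the primary hydroxyl by bromide through SN2 displacement of the alkoxyphosphonium ion under buffered conditions that spare the acetonide.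

Step 4
Reactants: 4 (4R)-4-(2-bromoethyl)-2,2,4-trimethyl-1,3-dioxolane; 5 2-methylcyclohex-2-en-1-one
Product: 8 (2R,3R)-2-allyl-2-methyl-3-R*-cyclohexan-1-one, via Grignard reagent 6 (not isolated), via magnesium enolate 7 (not isolated)
Conditions: (i) Mg, Et2O, reflux; (ii) 5, Cu(OTf)2 (3 mol %), chiral imidazolinium NHC precursor (4 mol %), Et2O, −30 °C; (iii) allyl iodide, DMPU, −30 °C → rt
Reagents that add atoms: allyl iodide (C=CCI)
Why: Cu–NHC-catalysed asymmetric conjugate addition of the Grignard reagent to the α-methyl enone sets C9 under catalyst control (ligand enantiomer chosen for 3R), and C-allylation of the resulting tetrasubstituted magnesium enolate anti to the new C9 substituent (conjugate addition–enolate trapping) should relay it to quaternary C10 with the methyl cis to the side chain.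

Step 5
Reactants: 8 (2R,3R)-2-allyl-2-methyl-3-R*-cyclohexan-1-one
Product: 9 (1R,2R,3R)-2-allyl-2-methyl-1-(2-methylbut-3-en-2-yl)-3-R*-cyclohexan-1-ol
Conditions: prenylmagnesium chloride, THF, −78 → −20 °C; aq. NH4Cl
Reagents that add atoms: prenylmagnesium chloride (CC(C)=CC[Mg]Cl)
Why: Allylic Grignard addition through a six-membered SE2′ transition state delivers the prenyl unit by its γ-carbon, so the hindered C5 ketone should give the 1,1-dimethylallyl carbinol, mainly by equatorial attack (5α-OH); this carbinol centre is removed in step 8.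

Step 6
Reactants: 9 (1R,2R,3R)-2-allyl-2-methyl-1-(2-methylbut-3-en-2-yl)-3-R*-cyclohexan-1-ol
Product: 10 4,4,10β-trimethyl-9β-R*-trans-decal-2-en-5α-ol
Conditions: second-generation Ru alkylidene catalyst [(H2IMes)Cl2Ru=CH(2-i-PrOC6H4)] (5 mol %), toluene (0.005 M), 80 °C
Reagents that add atoms: none
Why: Ring-closing olefin metathesis: the Ru alkylidene loads onto the unhindered C10 allyl group (the 3,3-dimethyl-substituted vinyl group on C4 neither initiates nor homodimerises), then undergoes intramolecular [2+2] cycloaddition/cycloreversion with that vinyl group and releases ethene, forming C2=C3. The closest known reaction type is RCM of 1,7-dienes that carry an allylic quaternary carbon to give cyclohexenes. It closes ring A as a six-membered carbocycle by joining the two terminal alkene carbons (C2 and C3) of a 1,7-diene held on the vicinal ring-B carbons C5 and C10. No new stereocentre is formed; C9 and C10 pass through unchanged, and either C5 epimer of 9 can cyclise (trans- or cis-fused) and converges at step 8. The selectivity needed is cyclisation over intermolecular cross-metathesis, which is secured by high dilution, by the gem-dialkyl compression from the C4 gem-dimethyl group and quaternary C10, and by the absence of any other alkene in 9; the free tertiary alcohol and the acetonide are inert to the catalyst.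

Step 7
Reactants: 10 4,4,10β-trimethyl-9β-R*-trans-decal-2-en-5α-ol
Product: 11 4,4,10β-trimethyl-9β-R*-trans-decalin-5α-ol
Conditions: H2 (1 atm), 10 % Pd/C, EtOAc, rt
Reagents that add atoms: none
Why: Heterogeneous catalytic hydrogenation saturates the only alkene (C2=C3) and creates no stereocentre.

Step 8
Reactants: 11 4,4,10β-trimethyl-9β-R*-trans-decalin-5α-ol
Product: 12 4,4,10β-trimethyl-9β-R*-decal-5-ene (9α-H)
Conditions: SOCl2, pyridine, 0 °C
Reagents that add atoms: none
Why: Dehydration of the tertiary alcohol via its chlorosulfite (E2 with pyridine) can only take a C6 hydrogen because C4 and C10 are quaternary, so the Δ5(6) alkene should be the sole regioisomer and the C5 stereocentre disappears.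

Step 9
Reactants: 12 4,4,10β-trimethyl-9β-R*-decal-5-ene
Product: 13 4,4,10β-trimethyl-9β-R*-decal-5-en-7-one
Conditions: t-BuOOH (70 % aq., 5 equiv), Rh2(cap)4 (1 mol %), ClCH2CH2Cl, 40 °C
Reagents that add atoms: tert-butyl hydroperoxide (CC(C)(C)OO)
Why: Dirhodium-catalysed allylic C–H oxidation with t-BuOOH, the reaction type that converts Δ5-steroids into 7-oxo-Δ5-steroids, should oxidise C7, the only allylic CH2 (C4 and C10 carry no hydrogen), to the enone.

Step 10
Reactants: 13 4,4,10β-trimethyl-9β-R*-decal-5-en-7-one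
Product: 14 4,4,8α,10β-tetramethyl-9β-R*-decal-5-en-7-one
Conditions: LDA, THF, −78 °C; MeI, −78 → 0 °C
Reagents that add atoms: iodomethane (CI)
Why: Kinetic enolate alkylation: C8 carries the only enolisable hydrogens (C6 is vinylic, C4 and C10 are quaternary), so LDA/MeI should methylate C8, whose configuration is irrelevant because it becomes sp2 in step 11.

Step 11
Reactants: 14 4,4,8α,10β-tetramethyl-9β-R*-decal-5-en-7-one
Product: 15 4,4,8,10β-tetramethyl-9β-R*-decalin-5,7-dien-7-yl trifluoromethanesulfonate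
Conditions: KHMDS, THF, −78 °C; PhNTf2, −78 → 0 °C
Reagents that add atoms: N-phenylbis(trifluoromethanesulfonimide) (O=S(=O)(N(c1ccccc1)S(=O)(=O)C(F)(F)F)C(F)(F)F)
Why: Enol triflate formation: deprotonation is again possible only at C8, so O-sulfonylation of the enolate should give the cross-conjugated dienyl triflate with the C7=C8(Me) bond in place.

Step 12
Reactants: 15 4,4,8,10β-tetramethyl-9β-R*-decalin-5,7-dien-7-yl trifluoromethanesulfonate
Product: 16 4,4,8,10β-tetramethyl-9β-R*-decalin-5,7-diene
Conditions: Pd(OAc)2 (5 mol %), PPh3 (10 mol %), n-Bu3N, HCO2H, DMF, 60 °C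
Reagents that add atoms: none
Why: Pd-catalysed formate reduction of the alkenyl triflate (oxidative addition, formate exchange, decarboxylation, reductive elimination) replaces OTf by H without moving the double bonds, giving the 5,7-diene.

Step 13
Reactants: 16 4,4,8,10β-tetramethyl-9β-R*-decalin-5,7-diene
Product: 18 4,4,8,10β-tetramethyl-9β-R*-trans-decal-7-en-6α-ol (5α-H), via alkylborane 17 (not isolated)
Conditions: BH3·THF, THF, 0 °C → rt; then aq. NaOH, 30 % H2O2, 0 °C → rt
Reagents that add atoms: hydrogen peroxide (OO)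
Why: Hydroboration–oxidation of the ring-fused 5,7-diene, by analogy with steroidal 5,7-dienes that give Δ7-6α-ols, should add boron to C6 and hydrogen to C5 syn from the α-face (opposite the C10 methyl and the β side chain on C9), setting C5 (trans ring fusion) and C6 in one event, and oxidation with retention gives the 6α-alcohol.

Step 14
Reactants: 18 4,4,8,10β-tetramethyl-9β-R*-trans-decal-7-en-6α-ol
Product: 19 4,4,8,10β-tetramethyl-9β-R*-trans-decal-7-en-6α-yl butanoate
Conditions: (n-PrCO)2O, Et3N, DMAP (cat.), CH2Cl2, rt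
Reagents that add atoms: butanoic anhydride (CCCC(=O)OC(=O)CCC)
Why: DMAP-catalysed acylation of the secondary equatorial allylic alcohol installs the butanoate with retention at C6.

Step 15
Reactants: 19 4,4,8,10β-tetramethyl-9β-R*-trans-decal-7-en-6α-yl butanoate
Product: 20 (13R)-15-nor-labd-7-ene-6α,13,14-triol 6-butanoate
Conditions: PPTS, MeOH, 40 °C
Reagents that add atoms: none
Why: Acid-catalysed transketalisation with methanol removes the isopropylidene group under conditions that should be too mild to ionise or cleave the allylic ester.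

Step 16
Reactants: 20 (13R)-15-nor-labd-7-ene-6α,13,14-triol 6-butanoate
Product: 21 (13R)-6α-butanoyloxy-13-hydroxy-15-nor-labd-7-en-14-al
Conditions: SO3·pyridine, DMSO, i-Pr2NEt, CH2Cl2, 0 °C
Reagents that add atoms: none
Why: Parikh–Doering oxidation converts the primary alcohol into the aldehyde without glycol cleavage and cannot touch the tertiary alcohol; C13 is quaternary and cannot epimerise.

Step 17
Reactants: 21 (13R)-6α-butanoyloxy-13-hydroxy-15-nor-labd-7-en-14-al
Product: 22 (5S,6S,9S,10R,13R)-labda-7,14-diene-6α,13-diol 6-butanoate (target)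
Conditions: Ph3PCH3Br, KHMDS, THF, 0 °C; then 21, −78 → 0 °C
Reagents that add atoms: methyltriphenylphosphonium bromide (C[P+](c1ccccc1)(c1ccccc1)c1ccccc1.[Br-])
Why: Wittig methylenation of the non-enolisable α-hydroxy aldehyde (excess ylide absorbs the OH proton) should give the vinyl carbinol, while the ester is inert to the ylide at low temperature.

**Compound list**

1 | (R)-citramalic acid, (2R)-2-hydroxy-2-methylbutanedioic acid | OC(=O)[C@](C)(O)CC(=O)O | starting material
2 | (2R)-2-methylbutane-1,2,4-triol | OC[C@](C)(O)CCO | intermediate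
3 | 2-[(4R)-2,2,4-trimethyl-1,3-dioxolan-4-yl]ethan-1-ol | C1OC(C)(C)O[C@]1(C)CCO | intermediate
4 | (4R)-4-(2-bromoethyl)-2,2,4-trimethyl-1,3-dioxolane | C1OC(C)(C)O[C@]1(C)CCBr | intermediate
5 | 2-methylcyclohex-2-en-1-one | CC1=CCCCC1=O | starting material
6 | {2-[(4R)-2,2,4-trimethyl-1,3-dioxolan-4-yl]ethyl}magnesium bromide | C1OC(C)(C)O[C@]1(C)CC[Mg]Br | intermediate
7 | bromomagnesium enolate of (3R)-2-methyl-3-R*-cyclohexan-1-one | C1OC(C)(C)O[C@]1(C)CC[C@H]2CCCC(O[Mg]Br)=C2C | intermediate
8 | (2R,3R)-2-allyl-2-methyl-3-R*-cyclohexan-1-one | C1OC(C)(C)O[C@]1(C)CC[C@H]2CCCC(=O)[C@]2(C)CC=C | intermediate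
9 | (1R,2R,3R)-2-allyl-2-methyl-1-(2-methylbut-3-en-2-yl)-3-R*-cyclohexan-1-ol | C1OC(C)(C)O[C@]1(C)CC[C@H]2CCC[C@@](O)(C(C)(C)C=C)[C@]2(C)CC=C | intermediate
10 | 4,4,10β-trimethyl-9β-R*-trans-decal-2-en-5α-ol | C1OC(C)(C)O[C@]1(C)CC[C@H]2CCC[C@@]3(O)C(C)(C)C=CC[C@]23C | intermediate
11 | 4,4,10β-trimethyl-9β-R*-trans-decalin-5α-ol | C1OC(C)(C)O[C@]1(C)CC[C@H]2CCC[C@@]3(O)C(C)(C)CCC[C@]23C | intermediate
12 | 4,4,10β-trimethyl-9β-R*-decal-5-ene (9α-H) | C1OC(C)(C)O[C@]1(C)CC[C@H]2CCC=C3C(C)(C)CCC[C@]23C | intermediate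
13 | 4,4,10β-trimethyl-9β-R*-decal-5-en-7-one | C1OC(C)(C)O[C@]1(C)CC[C@H]2CC(=O)C=C3C(C)(C)CCC[C@]23C | intermediate
14 | 4,4,8α,10β-tetramethyl-9β-R*-decal-5-en-7-one | C1OC(C)(C)O[C@]1(C)CC[C@H]2[C@H](C)C(=O)C=C3C(C)(C)CCC[C@]23C | intermediate
15 | 4,4,8,10β-tetramethyl-9β-R*-decalin-5,7-dien-7-yl trifluoromethanesulfonate | C1OC(C)(C)O[C@]1(C)CC[C@H]2C(C)=C(OS(=O)(=O)C(F)(F)F)C=C3C(C)(C)CCC[C@]23C | intermediate
16 | 4,4,8,10β-tetramethyl-9β-R*-decalin-5,7-diene | C1OC(C)(C)O[C@]1(C)CC[C@H]2C(C)=CC=C3C(C)(C)CCC[C@]23C | intermediate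
17 | 4,4,8,10β-tetramethyl-9β-R*-trans-decal-7-en-6α-ylborane (5α-H) | C1OC(C)(C)O[C@]1(C)CC[C@H]2C(C)=C[C@H](B)[C@H]3C(C)(C)CCC[C@]23C | intermediate
18 | 4,4,8,10β-tetramethyl-9β-R*-trans-decal-7-en-6α-ol (5α-H) | C1OC(C)(C)O[C@]1(C)CC[C@H]2C(C)=C[C@H](O)[C@H]3C(C)(C)CCC[C@]23C | intermediate
19 | 4,4,8,10β-tetramethyl-9β-R*-trans-decal-7-en-6α-yl butanoate | C1OC(C)(C)O[C@]1(C)CC[C@H]2C(C)=C[C@H](OC(=O)CCC)[C@H]3C(C)(C)CCC[C@]23C | intermediate
20 | (13R)-15-nor-labd-7-ene-6α,13,14-triol 6-butanoate | OC[C@](C)(O)CC[C@H]1C(C)=C[C@H](OC(=O)CCC)[C@H]2C(C)(C)CCC[C@]12C | intermediate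
21 | (13R)-6α-butanoyloxy-13-hydroxy-15-nor-labd-7-en-14-al | O=C[C@](C)(O)CC[C@H]1C(C)=C[C@H](OC(=O)CCC)[C@H]2C(C)(C)CCC[C@]12C | intermediate
22 | (5S,6S,9S,10R,13R)-labda-7,14-diene-6α,13-diol 6-butanoate | C=C[C@](C)(O)CC[C@H]1C(C)=C[C@H](OC(=O)CCC)[C@H]2C(C)(C)CCC[C@]12C | target

**Step count and risks**

Total step count: 17. Longest linear sequence: 17 steps (1 → 22; compound 5 and all reagents are bought).

Steps most likely to fail:

Step 13. Hydroboration may attack the C7=C8 bond instead of C5=C6 (boron at C7), or the allylic borane may migrate before oxidation and scramble the oxygen position. The fallback sets out from 12 and builds the oxygen pattern through a ketone instead: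
- hydroboration–oxidation of the isolated C5=C6 bond, whose regiochemistry is unambiguous, should give the saturated 6α-alcohol F1;
- DMP oxidation gives the trans-fused 6-ketone F2;
- IBX dehydrogenation, possible only towards C7–C8, gives the 7-en-6-one F3;
- conjugate addition of Me2CuLi gives the 8-methyl ketone F4;
- a second IBX dehydrogenation gives the 8-methyl-7-en-6-one F5;
- Meerwein–Ponndorf–Verley reduction under equilibrating conditions (Al(Oi-Pr)3, i-PrOH, reflux) should favour the equatorial 6α-alcohol, which is 18, where the route is rejoined.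

Step 5. The crowded magnesium alkoxide may revert (retro-allylation) and re-add through the α-carbon to give the linear prenyl carbinol, or the Grignard reagent may only enolise the ketone. The fallback sets out from 8 and builds the arm stepwise:
- Reformatsky reaction with ethyl 2-bromo-2-methylpropanoate and zinc gives the β-hydroxy ester F6;
- SOCl2/pyridine dehydration (only C6–H is available) gives the β,γ-unsaturated ester F7;
- DIBAL-H at −78 °C gives the neopentyl aldehyde F8;
- Wittig methylenation gives the triene F9, in which the 1,1-dimethylallyl arm sits on an sp2 C5;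
- RCM as in step 6 gives the bicyclic diene F10;
- hydrogenation with RhCl(PPh3)3, which reduces only the disubstituted C2=C3 bond, gives 12, where the route is rejoined.

Step 4. Enantioselectivity may erode in the conjugate addition of this functionalised Grignard reagent to the α-substituted enone, or the trapping may suffer O-allylation or poor trans selectivity. The fallback sets out from 4 (as its Grignard reagent 6) and bought cyclohex-2-en-1-one, and makes the quaternary centre in a separate alkylation:
- Cu/ferrocenyl-diphosphine-catalysed asymmetric conjugate addition to the unsubstituted enone, with trapping of the enolate by MeI, gives the trans-2-methyl-3-alkylcyclohexanone F11;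
- TMSCl/Et3N in hot DMF gives the more substituted silyl enol ether F12;
- MeLi followed by allyl bromide alkylates the regiodefined lithium enolate anti to the C9 substituent and gives 8, where the route is rejoined.

Further compounds
F1 | step 13 | 4,4,10β-trimethyl-9β-R*-trans-decalin-6α-ol (5α-H) | C1OC(C)(C)O[C@]1(C)CC[C@H]2CC[C@H](O)[C@H]3C(C)(C)CCC[C@]23C
F2 | step 13 | 4,4,10β-trimethyl-9β-R*-trans-decalin-6-one | C1OC(C)(C)O[C@]1(C)CC[C@H]2CCC(=O)[C@H]3C(C)(C)CCC[C@]23C
F3 | step 13 | 4,4,10β-trimethyl-9β-R*-trans-decal-7-en-6-one | C1OC(C)(C)O[C@]1(C)CC[C@H]2C=CC(=O)[C@H]3C(C)(C)CCC[C@]23C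
F4 | step 13 | 4,4,8,10β-tetramethyl-9β-R*-trans-decalin-6-one (C8 epimers) | C1OC(C)(C)O[C@]1(C)CC[C@H]2C(C)CC(=O)[C@H]3C(C)(C)CCC[C@]23C
F5 | step 13 | 4,4,8,10β-tetramethyl-9β-R*-trans-decal-7-en-6-one | C1OC(C)(C)O[C@]1(C)CC[C@H]2C(C)=CC(=O)[C@H]3C(C)(C)CCC[C@]23C
F6 | step 5 | ethyl 2-[(1S,2R,3R)-2-allyl-1-hydroxy-2-methyl-3-R*-cyclohexyl]-2-methylpropanoate | C1OC(C)(C)O[C@]1(C)CC[C@H]2CCC[C@@](O)(C(C)(C)C(=O)OCC)[C@]2(C)CC=C
F7 | step 5 | ethyl 2-[(5R,6R)-6-allyl-6-methyl-5-R*-cyclohex-1-en-1-yl]-2-methylpropanoate | C1OC(C)(C)O[C@]1(C)CC[C@H]2CCC=C(C(C)(C)C(=O)OCC)[C@]2(C)CC=C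
F8 | step 5 | 2-[(5R,6R)-6-allyl-6-methyl-5-R*-cyclohex-1-en-1-yl]-2-methylpropanal | C1OC(C)(C)O[C@]1(C)CC[C@H]2CCC=C(C(C)(C)C=O)[C@]2(C)CC=C
F9 | step 5 | (5R,6R)-6-allyl-6-methyl-1-(2-methylbut-3-en-2-yl)-5-R*-cyclohex-1-ene | C1OC(C)(C)O[C@]1(C)CC[C@H]2CCC=C(C(C)(C)C=C)[C@]2(C)CC=C
F10 | step 5 | 4,4,10β-trimethyl-9β-R*-decalin-2,5-diene | C1OC(C)(C)O[C@]1(C)CC[C@H]2CCC=C3C(C)(C)C=CC[C@]23C
F11 | step 4 | (2R,3R)-2-methyl-3-R*-cyclohexan-1-one (trans) | C1OC(C)(C)O[C@]1(C)CC[C@H]2CCCC(=O)[C@@H]2C
F12 | step 4 | (3R)-2-methyl-3-R*-1-(trimethylsilyloxy)cyclohex-1-ene | C1OC(C)(C)O[C@]1(C)CC[C@H]2CCCC(O[Si](C)(C)C)=C2C
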